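**Retrosynthetic overview**

- The last bond made is the b1–CH2 bridge to ring A, by joining the Mannich base at b1 of the ring B–ring C dimer with butyrylfilicinic acid (ring A, from phloroglucinol by C-acylation and geminal C-methylation).
- The strategy rests on the fully substituted central ring B: b1 (CH2 to ring A), b2 C–OH, b3 (CH2 to ring C), b4 C–OH, b5 C–butyryl, b6 C–OH. It is built de novo by an Alder–Rickert sequence. The dienol ether of 3-ethoxycyclohex-2-en-1-one supplies b3, b2, b1 and b6, 1-ethoxyhex-1-yn-3-one supplies b4 and b5, bonds b3–b4 and b5–b6 form, and the CH2–CH2 bridge leaves as ethylene.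
- Ring C enters complete. 2,4,6-Trimethoxytoluene is butyrylated before it is bromomethylated, so the benzylic bromide is hexasubstituted and cannot self-condense, and no acylation is needed once two phloroglucinol rings are present. Its ketone passes through the key step as a silyl enol ether.
- Ring order: ring C (purchased arene), ring B (formed in step 7), ring A (joined last). All five alkyl ethers are removed together with BBr3 after ring B exists.

Key step: step 7

Remark on the chemistry: the target has no stereocentre and is drawn as one enol tautomer. Compounds 7, 14 and 16 are racemic and their stereocentres do not survive. The Z geometry drawn for the ring C silyl enol ether in 8, 9, 16 and 17 is the one expected from LiN(iPr)2 in THF and is of no consequence, since the group is hydrolysed in step 7.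

**Route**

Step 1
Reactants: 1 2,4,6-trimethoxytoluene; 2 butanoyl chloride
Product: 3 1-(2,4,6-trimethoxy-3-methylphenyl)butan-1-one
Conditions: Bi(OTf)3 (5 mol %), MeNO2, 50 °C
Reagents that add atoms: none
Why: Friedel–Crafts acylation at one of the two equivalent free positions, each ortho/para to three methoxy groups, and the first acyl group deactivates the ring against a second.

Step 2
Reactants: 3 1-(2,4,6-trimethoxy-3-methylphenyl)butan-1-one
Product: 4 1-[3-(bromomethyl)-2,4,6-trimethoxy-5-methylphenyl]butan-1-one
Conditions: (CH2O)n, 33% HBr in AcOH, 40 °C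
Reagents that add atoms: formaldehyde (from paraformaldehyde), C=O; hydrogen bromide, Br
Why: Blanc-type bromomethylation at the only free ring position, which three methoxy groups still activate because the di-ortho-substituted ketone is twisted out of conjugation, and the fully substituted product cannot be benzylated further.

Step 3
Reactants: 5 3-ethoxycyclohex-2-en-1-one; 4 1-[3-(bromomethyl)-2,4,6-trimethoxy-5-methylphenyl]butan-1-one
Product: 7 6-[(3-butanoyl-2,4,6-trimethoxy-5-methylphenyl)methyl]-3-ethoxycyclohex-2-en-1-one (racemic), via lithium dienolate 6 (not isolated)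
Conditions: LiN(iPr)2 (1.1 equiv), THF, −78 °C; then 4, −78 °C → rt
Reagents that add atoms: none
Why: Stork–Danheiser kinetic alkylation, in which LiN(iPr)2 removes the C6 proton of the vinylogous ester and the cross-conjugated enolate displaces the benzylic bromide by SN2 faster than it exchanges protons with the hindered ring C ketone; the new C6 centre is racemic and is erased in step 4.

Step 4
Reactants: 7 6-[(3-butanoyl-2,4,6-trimethoxy-5-methylphenyl)methyl]-3-ethoxycyclohex-2-en-1-one
Product: 9 1-ethoxy-3-(trimethylsilyloxy)-4-{[2,4,6-trimethoxy-3-methyl-5-[(Z)-1-(trimethylsilyloxy)but-1-en-1-yl]phenyl]methyl}cyclohexa-1,3-diene, via dilithium bis-enolate 8 (not isolated)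
Conditions: LiN(iPr)2 (2.4 equiv), THF, −78 °C; Me3SiCl (3 equiv), −78 → 0 °C; pentane, filtration, no aqueous work-up
Reagents that add atoms: chlorotrimethylsilane, C[Si](C)(C)Cl
Why: Kinetic deprotonation at C6 of the vinylogous ester and at the α-CH2 of the ring C ketone followed by O-silylation of both enolates is the standard entry to 1-alkoxy-3-silyloxycyclohexa-1,3-dienes, and the excess base deliberately turns the ring C ketone into an inert silyl enol ether.

Step 5
Reactants: 2 butanoyl chloride; 10 N,O-dimethylhydroxylamine hydrochloride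
Product: 11 N-methoxy-N-methylbutanamide
Conditions: Et3N (2.2 equiv), CH2Cl2, 0 °C → rt
Reagents that add atoms: none
Why: N-Acylation of the hydroxylamine by the acid chloride (Weinreb amide formation) with triethylamine as acid scavenger.

Step 6
Reactants: 12 ethoxyacetylene; 11 N-methoxy-N-methylbutanamide
Product: 15 1-ethoxyhex-1-yn-3-one, via lithium ethoxyacetylide 13 (not isolated), via tetrahedral lithium adduct 14 (not isolated)
Conditions: n-BuLi, THF, −78 °C; then 11, −78 → −30 °C; cold aq NH4Cl, rapid extraction
Reagents that add atoms: none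
Why: Weinreb ketone synthesis, in which the acetylide adds once to give a chelated tetrahedral adduct that collapses only on quenching, so no tertiary alcohol forms, and the cold near-neutral quench spares the acid-sensitive ynol ether.

Step 7
Reactants: 9 1-ethoxy-3-(trimethylsilyloxy)-4-{[2,4,6-trimethoxy-3-methyl-5-[(Z)-1-(trimethylsilyloxy)but-1-en-1-yl]phenyl]methyl}cyclohexa-1,3-diene; 15 1-ethoxyhex-1-yn-3-one
Product: 18 1-[3-[(3-butanoyl-2,4-diethoxy-6-hydroxyphenyl)methyl]-2,4,6-trimethoxy-5-methylphenyl]butan-1-one, via bicyclo[2.2.2]octadiene adduct 16 (not isolated), via aryl trimethylsilyl ether 17 (not isolated)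
Conditions: PhMe, BHT (cat.), sealed tube, 70 °C then 150 °C; then 1 M HCl, THF, rt
Reagents that add atoms: none
Why: Proposed new method: the electron-rich diene of 9 should add to the push-pull ynone 15 in a [4+2] sense, either in a concerted asynchronous way or by Mukaiyama–Michael attack of the silyl enol ether carbon on the ethoxy-bearing alkyne carbon followed by closure of the allenolate carbon onto the ethoxy-stabilised oxocarbenium ion, giving bicyclo[2.2.2]octadiene 16, which on stronger heating loses its CH2–CH2 bridge as ethylene by retro-Diels–Alder reaction. The closest known reaction type is the Alder–Rickert reaction of 1-alkoxy-3-silyloxy- and 1,3-bis(silyloxy)cyclohexa-1,3-dienes with acetylenic ketones and esters, which gives resorcinol derivatives, whereas an alkyne bearing an alkoxy group next to the acyl group has not been used in it. Ring B is closed by an intermolecular [4+2] cycloaddition that forms b3–b4 and b5–b6, and the cyclohexane ring of the diene only holds the diene s-cis before two of its carbons are expelled. No stereocentre is set, because the two bridgehead centres of 16 vanish on aromatisation. The step needs one regiochemistry, the arylmethyl-bearing diene terminus bonding to the ethoxy-bearing alkyne carbon, and this is secured because both donors of the diene (OEt at C1, OSiMe3 at C3) put the largest HOMO coefficient on C4 while the carbonyl of 15 makes the β-carbon the electrophilic one. The cycloaddition is run at 70 °C before the temperature is raised because a free 1-ethoxyalkyne can lose ethylene by a retro-ene reaction above about 100 °C, and the acid work-up removes both trimethylsilyl groups.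

Step 8
Reactants: 18 1-[3-[(3-butanoyl-2,4-diethoxy-6-hydroxyphenyl)methyl]-2,4,6-trimethoxy-5-methylphenyl]butan-1-one
Product: 19 1-[3-[(3-butanoyl-2,4,6-trihydroxyphenyl)methyl]-2,4,6-trihydroxy-5-methylphenyl]butan-1-one
Conditions: BBr3 (10 equiv), CH2Cl2, −78 °C → rt; then H2O, 0 °C, degassed solvents
Reagents that add atoms: none
Why: Lewis-acid ether cleavage in which bromide removes each methyl and ethyl group by SN2 from the boron-complexed ether, assisted by chelation for the four alkoxy groups ortho to a ketone, while the acyl group on each ring protects the diarylmethane bridge from ipso-protonation.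

Step 9
Reactants: 20 phloroglucinol; 2 butanoyl chloride
Product: 21 1-(2,4,6-trihydroxyphenyl)butan-1-one
Conditions: AlCl3 (3.5 equiv), PhNO2, CH2Cl2, 0 → 60 °C; ice, aq HCl
Reagents that add atoms: none
Why: Friedel–Crafts C-acylation of phloroglucinol, whose three ring positions are equivalent, stopping at the chelated and deactivated monoketone.

Step 10
Reactants: 21 1-(2,4,6-trihydroxyphenyl)butan-1-one
Product: 22 2-butanoyl-3,5-dihydroxy-6,6-dimethylcyclohexa-2,4-dien-1-one (butyrylfilicinic acid)
Conditions: NaOMe (3 equiv), MeI (2.5 equiv), MeOH, 0 °C → rt; chromatography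
Reagents that add atoms: iodomethane, CI
Why: Base-mediated C-methylation of the acylphloroglucinol anion, the second methyl group entering at the same carbon and dearomatising the ring to the filicinic acid type, a known transformation that needs separation from other C-methylated products.

Step 11
Reactants: 19 1-[3-[(3-butanoyl-2,4,6-trihydroxyphenyl)methyl]-2,4,6-trihydroxy-5-methylphenyl]butan-1-one
Product: 23 1-[3-[[3-butanoyl-5-[(dimethylamino)methyl]-2,4,6-trihydroxyphenyl]methyl]-2,4,6-trihydroxy-5-methylphenyl]butan-1-one
Conditions: [Me2N=CH2]I (1.05 equiv), Et3N (1.1 equiv), MeCN, 0 °C → rt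
Reagents that add atoms: N,N-dimethylmethyleneiminium iodide, C=[N+](C)C.[I-]
Why: Mannich aminomethylation with a preformed iminium salt at b1, the only unsubstituted ring carbon of 19 since ring C is fully substituted.

Step 12
Reactants: 23 1-[3-[[3-butanoyl-5-[(dimethylamino)methyl]-2,4,6-trihydroxyphenyl]methyl]-2,4,6-trihydroxy-5-methylphenyl]butan-1-one; 22 2-butanoyl-3,5-dihydroxy-6,6-dimethylcyclohexa-2,4-dien-1-one
Product: 25 2-butanoyl-4-[[3-butanoyl-5-[(3-butanoyl-2,4,6-trihydroxy-5-methylphenyl)methyl]-2,4,6-trihydroxyphenyl]methyl]-3,5-dihydroxy-6,6-dimethylcyclohexa-2,4-dien-1-one (target), via ortho-quinone methide 24 (not isolated)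
Conditions: 1,4-dioxane, 85 °C, Ar; dilute aq HCl wash
Reagents that add atoms: none
Why: Thermal loss of dimethylamine from the ortho-hydroxybenzylamine gives an ortho-quinone methide at b1, which the nucleophilic ring CH carbon of 22 captures by Michael addition with rearomatisation of ring B, the known Mannich-base alkylation of 1,3-dicarbonyl compounds.

**Compound list**

1 | 2,4,6-trimethoxytoluene | Cc1c(OC)cc(OC)cc1OC | starting material
2 | butanoyl chloride | CCCC(=O)Cl | starting material
3 | 1-(2,4,6-trimethoxy-3-methylphenyl)butan-1-one | CCCC(=O)c1c(OC)cc(OC)c(C)c1OC | intermediate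
4 | 1-[3-(bromomethyl)-2,4,6-trimethoxy-5-methylphenyl]butan-1-one | CCCC(=O)c1c(OC)c(C)c(OC)c(CBr)c1OC | intermediate
5 | 3-ethoxycyclohex-2-en-1-one | CCOC1=CC(=O)CCC1 | starting material
6 | lithium 5-ethoxycyclohexa-1,5-dien-1-olate | CCOC1=CC(O[Li])=CCC1 | intermediate (not isolated)
7 | 6-[(3-butanoyl-2,4,6-trimethoxy-5-methylphenyl)methyl]-3-ethoxycyclohex-2-en-1-one, racemic | CCOC1=CC(=O)C(Cc2c(OC)c(C)c(OC)c(C(=O)CCC)c2OC)CC1 | intermediate
8 | dilithium bis-enolate of 7 (ring dienolate at C1/C6 and Z-enolate of the ring C ketone) | CCOC1=CC(O[Li])=C(Cc2c(OC)c(C)c(OC)c(/C(O[Li])=C/CC)c2OC)CC1 | intermediate (not isolated)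
9 | 1-ethoxy-3-(trimethylsilyloxy)-4-{[2,4,6-trimethoxy-3-methyl-5-[(Z)-1-(trimethylsilyloxy)but-1-en-1-yl]phenyl]methyl}cyclohexa-1,3-diene | CCOC1=CC(O[Si](C)(C)C)=C(Cc2c(OC)c(C)c(OC)c(/C(O[Si](C)(C)C)=C/CC)c2OC)CC1 | intermediate
10 | N,O-dimethylhydroxylamine hydrochloride | CNOC.Cl | starting material
11 | N-methoxy-N-methylbutanamide | CCCC(=O)N(C)OC | intermediate
12 | ethoxyacetylene | C#COCC | starting material
13 | lithium ethoxyacetylide | [Li]C#COCC | intermediate (not isolated)
14 | lithium 1-ethoxy-3-[methoxy(methyl)amino]hex-1-yn-3-olate, racemic | CCCC(O[Li])(C#COCC)N(C)OC | intermediate (not isolated)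
15 | 1-ethoxyhex-1-yn-3-one | CCCC(=O)C#COCC | intermediate
16 | 1-[2,4-diethoxy-6-(trimethylsilyloxy)-1-{[2,4,6-trimethoxy-3-methyl-5-[(Z)-1-(trimethylsilyloxy)but-1-en-1-yl]phenyl]methyl}bicyclo[2.2.2]octa-2,5-dien-3-yl]butan-1-one, racemic, bridgehead configurations tied by the bicycle | CCCC(=O)C1=C(OCC)C2(Cc3c(OC)c(C)c(OC)c(/C(O[Si](C)(C)C)=C/CC)c3OC)CCC1(OCC)C=C2O[Si](C)(C)C | intermediate (not isolated)
17 | 1-[2,6-diethoxy-4-(trimethylsilyloxy)-3-{[2,4,6-trimethoxy-3-methyl-5-[(Z)-1-(trimethylsilyloxy)but-1-en-1-yl]phenyl]methyl}phenyl]butan-1-one | CCCC(=O)c1c(OCC)cc(O[Si](C)(C)C)c(Cc2c(OC)c(C)c(OC)c(/C(O[Si](C)(C)C)=C/CC)c2OC)c1OCC | intermediate (not isolated)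
18 | 1-[3-[(3-butanoyl-2,4-diethoxy-6-hydroxyphenyl)methyl]-2,4,6-trimethoxy-5-methylphenyl]butan-1-one | CCCC(=O)c1c(OCC)cc(O)c(Cc2c(OC)c(C)c(OC)c(C(=O)CCC)c2OC)c1OCC | intermediate
19 | 1-[3-[(3-butanoyl-2,4,6-trihydroxyphenyl)methyl]-2,4,6-trihydroxy-5-methylphenyl]butan-1-one | CCCC(=O)c1c(O)cc(O)c(Cc2c(O)c(C)c(O)c(C(=O)CCC)c2O)c1O | intermediate
20 | phloroglucinol (benzene-1,3,5-triol) | Oc1cc(O)cc(O)c1 | starting material
21 | 1-(2,4,6-trihydroxyphenyl)butan-1-one | CCCC(=O)c1c(O)cc(O)cc1O | intermediate
22 | 2-butanoyl-3,5-dihydroxy-6,6-dimethylcyclohexa-2,4-dien-1-one (butyrylfilicinic acid) | CCCC(=O)C1=C(O)C=C(O)C(C)(C)C1=O | intermediate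
23 | 1-[3-[[3-butanoyl-5-[(dimethylamino)methyl]-2,4,6-trihydroxyphenyl]methyl]-2,4,6-trihydroxy-5-methylphenyl]butan-1-one | CCCC(=O)c1c(O)c(CN(C)C)c(O)c(Cc2c(O)c(C)c(O)c(C(=O)CCC)c2O)c1O | intermediate
24 | 4-butanoyl-2-[(3-butanoyl-2,4,6-trihydroxy-5-methylphenyl)methyl]-3,5-dihydroxy-6-methylidenecyclohexa-2,4-dien-1-one | C=C1C(=O)C(Cc2c(O)c(C)c(O)c(C(=O)CCC)c2O)=C(O)C(C(=O)CCC)=C1O | intermediate (not isolated)
25 | 2-butanoyl-4-[[3-butanoyl-5-[(3-butanoyl-2,4,6-trihydroxy-5-methylphenyl)methyl]-2,4,6-trihydroxyphenyl]methyl]-3,5-dihydroxy-6,6-dimethylcyclohexa-2,4-dien-1-one | CCCC(=O)C1=C(O)C(Cc2c(O)c(Cc3c(O)c(C)c(O)c(C(=O)CCC)c3O)c(O)c(C(=O)CCC)c2O)=C(O)C(C)(C)C1=O | target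

**Step count**

Total: 12 steps. Longest linear sequence: 8 steps (1, 2, 3, 4, 7, 8, 11, 12).

**Steps most likely to fail**

Step 7 (Proposed new method). Cycloaddition at the fully substituted diene terminus may be slow. The ynol ether could then lose ethylene by retro-ene reaction. The first C–C bond could also be followed by loss of ethoxytrimethylsilane (substitution at the alkyne carbon) in place of ring closure, or the partners could combine with the opposite orientation. The fallback uses known chemistry and builds the ring B–ring C bond on a preformed phloroglucinol. It sets out from bromide 4 and ketone 21. The sodium salt of 21 (NaOMe, MeOH, 0 °C, 21 in excess) should be C-benzylated by 4 to give 1-[3-[(3-butanoyl-2,4,6-trimethoxy-5-methylphenyl)methyl]-2,4,6-trihydroxyphenyl]butan-1-one F1. BBr3 in CH2Cl2 should then cleave its three methyl ethers, and the sequence comes back to the route at 19.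

Step 12. At the temperature needed to expel dimethylamine from the phenolic Mannich base, either methylene bridge may reopen by retro-Michael reaction and the dimers may scramble. The quinone methide may also be recaptured by the amine. The fallback reverses the roles of the partners so that the electrophile forms under milder conditions. It sets out from 22 and 19. Compound 22 and [Me2N=CH2]I with Et3N in CH2Cl2 at 0 °C should give 2-butanoyl-4-[(dimethylamino)methyl]-3,5-dihydroxy-6,6-dimethylcyclohexa-2,4-dien-1-one F2. This vinylogous-acid Mannich base should lose dimethylamine at 25–40 °C in AcOH buffered with NaOAc to give 2-butanoyl-3-hydroxy-6,6-dimethyl-4-methylidenecyclohex-2-ene-1,5-dione F3. Carbon b1 of 19 should trap F3 in the same flask, and the sequence comes back to the route at 25.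

Step 2. Substitution at the last, hindered position of a ring deactivated by the ketone may be slow, and HBr may cleave the methyl ether chelated to the ketone before the bromomethyl group is in place. The fallback introduces the carbon as an aldehyde under non-protic conditions. It sets out from 3. Rieche formylation (Cl2CHOMe, TiCl4, CH2Cl2, −20 → 0 °C) should give 3-butanoyl-2,4,6-trimethoxy-5-methylbenzaldehyde F4. NaBH4 in MeOH at −20 °C should reduce the aldehyde in preference to the di-ortho-substituted ketone to give 1-[3-(hydroxymethyl)-2,4,6-trimethoxy-5-methylphenyl]butan-1-one F5. Brief treatment with 48% aq HBr in CH2Cl2 at 0 °C should convert F5 into the bromide, and the sequence comes back to the route at 4.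

**Further compounds**

F1 | step 7 | 1-[3-[(3-butanoyl-2,4,6-trimethoxy-5-methylphenyl)methyl]-2,4,6-trihydroxyphenyl]butan-1-one | CCCC(=O)c1c(O)cc(O)c(Cc2c(OC)c(C)c(OC)c(C(=O)CCC)c2OC)c1O
F2 | step 12 | 2-butanoyl-4-[(dimethylamino)methyl]-3,5-dihydroxy-6,6-dimethylcyclohexa-2,4-dien-1-one | CCCC(=O)C1=C(O)C(CN(C)C)=C(O)C(C)(C)C1=O
F3 | step 12 | 2-butanoyl-3-hydroxy-6,6-dimethyl-4-methylidenecyclohex-2-ene-1,5-dione | CCCC(=O)C1=C(O)C(=C)C(=O)C(C)(C)C1=O
F4 | step 2 | 3-butanoyl-2,4,6-trimethoxy-5-methylbenzaldehyde | CCCC(=O)c1c(OC)c(C)c(OC)c(C=O)c1OC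
F5 | step 2 | 1-[3-(hydroxymethyl)-2,4,6-trimethoxy-5-methylphenyl]butan-1-one | CCCC(=O)c1c(OC)c(C)c(OC)c(CO)c1OC
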